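The readings were computed for substances that don't exist, and the scatter is random.

The ash run left 9.9% of left-handed substrate and 10.0% of right-handed substrate at 6.00 h, in percent of the two charged together, after both had been coupled with reagent on the single-handed free catalyst while the racemization catalyst interconverted them.

| setting | cedar | birch | ash | flask |
|---|---|---|---|---|
| left-handed substrate | 0.17 M | 0.17 M | 0.17 M | 0.17 M |
| right-handed substrate | 0.17 M | 0.17 M | 0.17 M | 0.17 M |
| reagent | 3 equiv | 3 equiv | 3 equiv | 3.00 equiv |
| free catalyst | 5 mol% | 5 mol% | 5 mol% | 5 mol% |
| racemization catalyst | 10 mol% | 10 mol% | 20 mol% | 10 mol% |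
| added ligand | 19 mM | 76 mM | 38 mM | 38 mM |
| remark | run made earlier | run made earlier | run made earlier |  |
| time |  |  |  | 8.0 h |

- cedar (time / h: left-handed substrate / %, right-handed substrate / %, left-handed product / %): 1.00: 15.0, 15.0, 48.6; 2.00: 10.4, 11.0, 53.2; 3.00: 10.0, 11.3, 55.0; 4.00: 9.9, 10.1, 55.1; 5.00: 10.1, 10.4, 55.9; 6.00: 9.4, 9.8, 55.3
- birch (time / h: left-handed substrate / %, right-handed substrate / %, left-handed product / %): 1.00: 15.7, 17.3, 45.2; 2.00: 13.6, 13.7, 51.3; 3.00: 12.6, 10.9, 53.6; 4.00: 11.4, 11.3, 53.6; 5.00: 10.6, 11.0, 53.6; 6.00: 10.0, 11.3, 55.2
- ash (time / h: left-handed substrate / %, right-handed substrate / %, left-handed product / %): 0.500: 21.6, 21.9, 39.7; 1.00: 15.7, 15.6, 48.1; 2.00: 11.7, 11.8, 53.9; 3.00: 10.3, 9.8, 55.4; 6.00: 9.9, 10.0, 56.4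

(standard deviation of a reading: 0.5 percentage points)

- free catalyst is single-handed; left-handed substrate and right-handed substrate are mirror images of each other, charged as a racemate, each of them at the stated concentration
- steps that have been proposed: free catalyst + added ligand <-> idle complex; 2 reagent -> homo dimer; reagent + free catalyst + right-handed substrate -> free catalyst + right-handed product; free catalyst -> spent catalyst; reagent + free catalyst + left-handed substrate -> free catalyst + left-handed product; left-handed substrate + racemization catalyst <-> right-handed substrate + racemization catalyst
- an excess is below zero if the other one leads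

1. part of the left-handed substrate and right-handed substrate charged together that has reacted at 8.0 h
2. excess of left-handed product over right-handed product in the product at 8.0 h
3. excess of right-handed substrate over left-handed substrate among what is left of the two at 8.0 h

From that leftover the reach came to 1.61. By reach I mean the natural logarithm of [left-handed substrate] + [right-handed substrate] at the charge over the same sum remaining, which is the time integral of a pseudo-first-order rate constant.

My second way used earlier ash readings. Reach was 1.16 at 1.00 h and 1.45 at 2.00 h, so the second hour added 0.247 of the first hour's gain. If each hour repeated that fraction, the series summed to 1.54. That stood below the late reading by 0.0700. The series carried one ratio from two early readings forward to every later hour, whereas 1.61 was read directly at 6.00 h, so I judged the series the one that cheated and kept 1.61.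

The cedar run, with 19 mM of added ligand against 38 mM in ash and with the flask's 10 mol% of racemization catalyst, gave a reach of 1.65 at 6.00 h. For the flask I therefore reckoned 80.1% reacted by 8.0 h.

The forecast gave c 80% (78.8% to 81.2%), eP 39.5% (37.8% to 41.2%) and eS 0% (−1% to 1.5%), holding that “the ligand scales coupling and death equally, so total turnover stays fixed”.

The flask gave c 79.5%, eP 37.9% and eS 0%, each inside the forecast's range.

    free catalyst + added ligand ⇌ idle complex (K = 6.90 M⁻¹, k = 1.00 M⁻¹ min⁻¹)
    2 reagent → homo dimer (k = 0.00830 M⁻¹ min⁻¹)
    reagent + free catalyst + right-handed substrate → free catalyst + right-handed product (k = 8.20 M⁻² min⁻¹)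
    free catalyst → spent catalyst (k = 0.0180 min⁻¹)
    reagent + free catalyst + left-handed substrate → free catalyst + left-handed product (k = 21.0 M⁻² min⁻¹)
    left-handed substrate + racemization catalyst ⇌ right-handed substrate + racemization catalyst, rate k6*[racemization catalyst]*[left-handed substrate] forward; the back reaction follows from the equilibrium constant (k = 3.10 M⁻¹ min⁻¹)

Until 1.60 h the flask's coupling of left-handed substrate ran, with 93% of its turnover up to 8.0 h done by then, while free catalyst fell from 38.8% at 0.800 h to 2.64% at 4.00 h. Afterwards the flask's substrates stood at 10.2% and 10.2% at 8.00 h, while homo dimer rose from 0.0693 M at 4.00 h to 0.0839 M. The flask's reach was 1.58. A run that breaks the forecast's plateau is the neighbour charged with 0.750 equiv of reagent, a quarter of the recipe's. Scaling reach by that quarter gave 0.404, meaning 33.2% reacted. That neighbour reached 30.4%, with 21.7% left-handed product and 8.75% right-handed product.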